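## Retrosynthetic overview

1. Target 29 ⇒ diol 24: both esters go on last, the C4 (S)-2-methylbutanoate first and the hindered C5 angelate second.
2. Seven-membered ring (formed last): C6–C7 bond by a polarity-reversed reductive coupling. The inner isopropenyl carbon, a cation site in ionic chemistry, becomes a nucleophilic tertiary radical by H-atom transfer and adds to the C=N carbon that stands in for the cyclobutanone carbonyl; loss of N2 leaves C7–H.
3. Cyclobutane and six-membered ring (formed together, first): intramolecular vinylketene–alkene [2+2] of an acyclic C15 acid. The alkene face is set by the silyloxy group at C5 of the acid, which later becomes the enone carbonyl.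
4. C15 acid ⇒ three C5 units (prenal and two methyl 3-methylbut-2-enoate units), joined by two catalyst-controlled vinylogous Mukaiyama aldol reactions; the threo diol and the isopropenyl group come from a hydroxy-directed singlet-oxygen ene reaction.

Assumption: tricyclic compounds are numbered as tricyclo[5.4.0.0^2,8]undecanes (C11 ketone, C9=C10 alkene, C4 and C5 oxygenated, C6 = CMe2, C7 = CH next to C6).
Assumption: the bisphosphoramide antipode in steps 2 and 7 is the one that sends the dienolate to the Si face of the aldehyde.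
Assumption: salts that are only protonated or hydrolysed in the aqueous work-up are not numbered as intermediates.

## Route

Step 1
Reactants: 1 methyl 3-methylbut-2-enoate
Product: 3 tert-butyl[(1-methoxy-3-methylbuta-1,3-dien-1-yl)oxy]dimethylsilane, via lithium dienolate 2 (not isolated)
Conditions: LiN(iPr)2, THF/DMPU, −78 °C; then TBSCl, −78 °C to rt
Reagents that add atoms: tert-butylchlorodimethylsilane, CC(C)(C)[Si](C)(C)Cl
Why: Kinetic γ-deprotonation of the senecioate and O-silylation of the extended enolate give the silyl dienolate (silyl ketene acetal formation); no stereocentre is made and the ketene acetal geometry is of no consequence.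

Step 2
Reactants: 4 prenal (3-methylbut-2-enal); 3 silyl dienolate
Product: 5 methyl (2E,5S)-5-hydroxy-3,7-dimethylocta-2,6-dienoate
Conditions: SiCl4, chiral binaphthyldiamine bisphosphoramide (Si-face antipode, 5 mol%), iPr2NEt (10 mol%), CH2Cl2, −78 °C; aq. NaHCO3
Reagents that add atoms: none
Why: Catalytic enantioselective vinylogous Mukaiyama aldol reaction (Lewis-base-activated SiCl4), in which the dienolate attacks through its γ-carbon on the Si face of the bound enal, setting C5 as S and giving the E-enoate.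

Step 3
Reactants: 5 hydroxy dienoate
Product: 7 methyl (2E,5S,6S)-5,6-dihydroxy-3,7-dimethylocta-2,7-dienoate, via allylic hydroperoxide 6 (not isolated)
Conditions: O2, tetraphenylporphyrin (cat.), visible light, CH2Cl2, −20 °C; then PPh3, −20 to 0 °C
Reagents that add atoms: dioxygen, O=O
Why: Schenck ene reaction of singlet oxygen with the electron-rich trisubstituted alkene only (the enoate is inert), in which the carbinol hydrogen eclipses the alkene to avoid A(1,3) strain and the hydroxyl hydrogen-bonds the incoming oxygen onto its own face, so the threo (5S,6S) hydroperoxide forms with a methyl hydrogen abstracted (isopropenyl group) and PPh3 then reduces the O–O bond without touching C6.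

Step 4
Reactants: 7 diol
Product: 8 methyl (2E)-4-[(4S,5S)-2,2-dimethyl-5-(prop-1-en-2-yl)-1,3-dioxolan-4-yl]-3-methylbut-2-enoate
Conditions: 2,2-dimethoxypropane, PPTS (cat.), CH2Cl2, rt
Reagents that add atoms: 2,2-dimethoxypropane, COC(C)(C)OC
Why: Acid-catalysed transketalisation (acetonide formation) masks both hydroxyls as a trans-dioxolane that withstands the hydride, Lewis acid, ketene and radical steps, with the stereocentres untouched.

Step 5
Reactants: 8 acetonide ester
Product: 9 (2E)-4-[(4S,5S)-2,2-dimethyl-5-(prop-1-en-2-yl)-1,3-dioxolan-4-yl]-3-methylbut-2-en-1-ol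
Conditions: iBu2AlH (2.5 equiv), CH2Cl2, −78 °C
Reagents that add atoms: none
Why: 1,2-Reduction of the conjugated ester by the aluminium hydride gives the allylic alcohol and leaves the E-alkene, the acetonide and the isopropenyl group intact.

Step 6
Reactants: 9 allylic alcohol
Product: 10 (2E)-4-[(4S,5S)-2,2-dimethyl-5-(prop-1-en-2-yl)-1,3-dioxolan-4-yl]-3-methylbut-2-enal
Conditions: MnO2 (excess), CH2Cl2, rt
Reagents that add atoms: none
Why: Chemoselective allylic oxidation of the primary allylic alcohol to the enal under neutral conditions that do not isomerise the E-alkene.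

Step 7
Reactants: 10 enal; 3 silyl dienolate
Product: 11 methyl (2E,5S,6E)-8-[(4S,5S)-2,2-dimethyl-5-(prop-1-en-2-yl)-1,3-dioxolan-4-yl]-5-hydroxy-3,7-dimethylocta-2,6-dienoate
Conditions: SiCl4, chiral binaphthyldiamine bisphosphoramide (Si-face antipode, 5 mol%), iPr2NEt (10 mol%), CH2Cl2, −78 °C; aq. NaHCO3
Reagents that add atoms: none
Why: Second vinylogous Mukaiyama aldol reaction under the same catalyst control, in which Si-face attack on the enal sets the new C5 carbinol as S regardless of the remote dioxolane and completes the C15 chain; this carbinol later becomes the enone carbonyl, so its only stereochemical task is to steer step 10.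

Step 8
Reactants: 11 hydroxy ester
Product: 12 methyl (2E,5S,6E)-8-[(4S,5S)-2,2-dimethyl-5-(prop-1-en-2-yl)-1,3-dioxolan-4-yl]-3,7-dimethyl-5-[(triethylsilyl)oxy]octa-2,6-dienoate
Conditions: TESCl, imidazole, CH2Cl2, 0 °C
Reagents that add atoms: chlorotriethylsilane, CC[Si](CC)(CC)Cl
Why: Silyl ether formation protects the carbinol from the acid chloride step and makes it the bulky group that steers the cycloaddition.

Step 9
Reactants: 12 silyl ether ester
Product: 13 (2E,5S,6E)-8-[(4S,5S)-2,2-dimethyl-5-(prop-1-en-2-yl)-1,3-dioxolan-4-yl]-3,7-dimethyl-5-[(triethylsilyl)oxy]octa-2,6-dienoic acid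
Conditions: LiOH, THF/MeOH/H2O, rt; then dilute HCl to pH 4, 0 °C
Reagents that add atoms: lithium hydroxide, [Li+].[OH-]
Why: Saponification of the methyl ester, in which the E-enoate cannot lactonise and the TES ether and acetonide survive the brief pH 4 work-up.

Step 10
Reactants: 13 acid
Product: 16 (1R,4S,5R,7R)-7-{[(4S,5S)-2,2-dimethyl-5-(prop-1-en-2-yl)-1,3-dioxolan-4-yl]methyl}-7-methyl-2-methylidene-4-[(triethylsilyl)oxy]bicyclo[3.1.1]heptan-6-one, via acid chloride 14 (not isolated), via vinylketene 15 (not isolated)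
Conditions: 1-chloro-N,N,2-trimethylprop-1-en-1-amine, CH2Cl2, 0 °C to rt; then Et3N, toluene, 110 °C, slow addition (0.005 M)
Reagents that add atoms: none
Why: Loss of HCl from the C3 methyl of the acid chloride gives a vinylketene that undergoes the known intramolecular ketene–alkene [2+2] cycloaddition to a 2-methylidenebicyclo[3.1.1]heptan-6-one: the ketene carbonyl carbon bonds to the less substituted alkene carbon, suprafacial addition to the E-alkene puts the new ring methyl over the three-carbon bridge and the side chain towards the ketone, and the alkene face is the one that leaves the TES-oxy group anti to the methyl-bearing bridge, which fixes C1, C5 and C7 as drawn.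

Step 11
Reactants: 16 bicyclic ketone
Product: 18 N'-[(1R,4S,5S,7R)-7-{[(4S,5S)-2,2-dimethyl-5-(prop-1-en-2-yl)-1,3-dioxolan-4-yl]methyl}-4-hydroxy-7-methyl-2-methylidenebicyclo[3.1.1]heptan-6-ylidene]-4-methylbenzenesulfonohydrazide, via silyl ether tosylhydrazone 17 (not isolated)
Conditions: TsNHNH2, PPTS (20 mol%), MeOH, rt
Reagents that add atoms: 4-methylbenzenesulfonohydrazide, Cc1ccc(cc1)S(=O)(=O)NN
Why: Hydrazone formation at the strained cyclobutanone (the only ketone present) and acid methanolysis of the TES ether run in the same flask, while the acetonide stays; the C=N geometry is not assigned and does not matter.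

Step 12
Reactants: 18 hydroxy tosylhydrazone
Product: 20 N'-[(1R,5S,7R)-7-{[(4S,5S)-2,2-dimethyl-5-(prop-1-en-2-yl)-1,3-dioxolan-4-yl]methyl}-2,7-dimethyl-4-oxobicyclo[3.1.1]hept-2-en-6-ylidene]-4-methylbenzenesulfonohydrazide, via methylidene ketone 19 (not isolated)
Conditions: nPr4N[RuO4] (5 mol%), N-methylmorpholine N-oxide, 4 Å sieves, CH2Cl2, rt; then DBU, rt
Reagents that add atoms: none
Why: Ley–Griffith oxidation gives the β,γ-unsaturated ketone, and DBU moves the exocyclic alkene into conjugation through the doubly activated CH2 (base-mediated isomerisation); the methylidene has to be gone before step 13 because a radical at that carbon would open the cyclobutane, and the hydrazone shields the four-ring carbon from retro-Claisen cleavage.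

Step 13
Reactants: 20 enone tosylhydrazone
Product: 23 (1R,2R,4S,5S,7S,8R)-4,5-(isopropylidenedioxy)-2,6,6,9-tetramethyltricyclo[5.4.0.0^2,8]undec-9-en-11-one, via tosylhydrazide 21 (not isolated), via diazene 22 (not isolated)
Conditions: Fe(acac)3 (30 mol%), PhSiH3, EtOH, 60 °C, 0.01 M; then Et3N, 80 °C
Reagents that add atoms: none
Why: Proposed new method: hydrogen-atom transfer from the iron hydride to the CH2 terminus of the isopropenyl group turns its inner carbon, a cation site in ionic chemistry, into a nucleophilic tertiary radical (a carbanion-type, reversed-polarity synthon) that adds 7-exo to the equally electrophilic C=N carbon of the strained four-ring hydrazone from the only face the tether reaches, the hydrazinyl radical is reduced to the tosylhydrazide, and Et3N then expels sulfinate and N2 so that C7 ends with H on the enone side (the only geometry the cage allows); the closest known reaction type is the iron-hydride radical reductive alkylation of alkenes by tethered tosylhydrazones, known for five- and six-membered rings.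

Step 14
Reactants: 23 tricyclic acetonide
Product: 24 (1R,2R,4S,5S,7S,8R)-4,5-dihydroxy-2,6,6,9-tetramethyltricyclo[5.4.0.0^2,8]undec-9-en-11-one
Conditions: AcOH/H2O/THF (3:1:1), 40 °C
Reagents that add atoms: none
Why: Acetal hydrolysis of the strained trans-fused acetonide frees the trans-diol under acid mild enough for the enone cage.

Step 15
Reactants: 24 diol; 25 (2S)-2-methylbutanoic anhydride
Product: 26 (1R,2R,4S,5S,7S,8R)-5-hydroxy-2,6,6,9-tetramethyl-11-oxotricyclo[5.4.0.0^2,8]undec-9-en-4-yl (2S)-2-methylbutanoate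
Conditions: Et3N, DMAP (10 mol%), CH2Cl2, −20 to 0 °C
Reagents that add atoms: none
Why: DMAP-catalysed acylation goes to the C4 hydroxyl because the C5 hydroxyl sits next to the quaternary CMe2 carbon (steric differentiation), and the acyl stereocentre comes in unchanged from the anhydride.

Step 16
Reactants: 26 hydroxy ester; 27 angelic acid ((2Z)-2-methylbut-2-enoic acid)
Product: 29 (1R,2R,4S,5S,7S,8R)-2,6,6,9-tetramethyl-4-{[(2S)-2-methylbutanoyl]oxy}-11-oxotricyclo[5.4.0.0^2,8]undec-9-en-5-yl (2Z)-2-methylbut-2-enoate, via mixed anhydride 28 (not isolated)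
Conditions: 27, 2,4,6-trichlorobenzoyl chloride, Et3N, toluene, rt; then 26, DMAP, toluene, 75 °C
Reagents that add atoms: none
Why: Yamaguchi esterification through the mixed trichlorobenzoic anhydride forces acylation of the hindered C5 hydroxyl without strong base, which keeps the Z geometry of the angelate.

## Compound list

1 | methyl 3-methylbut-2-enoate | COC(=O)C=C(C)C | starting material
2 | lithium 1-methoxy-3-methylbuta-1,3-dien-1-olate | [Li+].[O-]C(OC)=CC(C)=C | intermediate
3 | tert-butyl[(1-methoxy-3-methylbuta-1,3-dien-1-yl)oxy]dimethylsilane (ketene acetal geometry not assigned) | COC(=CC(C)=C)O[Si](C)(C)C(C)(C)C | intermediate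
4 | 3-methylbut-2-enal (prenal) | CC(C)=CC=O | starting material
5 | methyl (2E,5S)-5-hydroxy-3,7-dimethylocta-2,6-dienoate | COC(=O)/C=C(\C)C[C@H](O)C=C(C)C | intermediate
6 | methyl (2E,5S,6S)-6-hydroperoxy-5-hydroxy-3,7-dimethylocta-2,7-dienoate | COC(=O)/C=C(\C)C[C@H](O)[C@@H](OO)C(C)=C | intermediate
7 | methyl (2E,5S,6S)-5,6-dihydroxy-3,7-dimethylocta-2,7-dienoate | COC(=O)/C=C(\C)C[C@H](O)[C@@H](O)C(C)=C | intermediate
8 | methyl (2E)-4-[(4S,5S)-2,2-dimethyl-5-(prop-1-en-2-yl)-1,3-dioxolan-4-yl]-3-methylbut-2-enoate | COC(=O)/C=C(\C)C[C@@H]1OC(C)(C)O[C@H]1C(C)=C | intermediate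
9 | (2E)-4-[(4S,5S)-2,2-dimethyl-5-(prop-1-en-2-yl)-1,3-dioxolan-4-yl]-3-methylbut-2-en-1-ol | OC/C=C(\C)C[C@@H]1OC(C)(C)O[C@H]1C(C)=C | intermediate
10 | (2E)-4-[(4S,5S)-2,2-dimethyl-5-(prop-1-en-2-yl)-1,3-dioxolan-4-yl]-3-methylbut-2-enal | O=C/C=C(\C)C[C@@H]1OC(C)(C)O[C@H]1C(C)=C | intermediate
11 | methyl (2E,5S,6E)-8-[(4S,5S)-2,2-dimethyl-5-(prop-1-en-2-yl)-1,3-dioxolan-4-yl]-5-hydroxy-3,7-dimethylocta-2,6-dienoate | COC(=O)/C=C(\C)C[C@H](O)/C=C(\C)C[C@@H]1OC(C)(C)O[C@H]1C(C)=C | intermediate
12 | methyl (2E,5S,6E)-8-[(4S,5S)-2,2-dimethyl-5-(prop-1-en-2-yl)-1,3-dioxolan-4-yl]-3,7-dimethyl-5-[(triethylsilyl)oxy]octa-2,6-dienoate | COC(=O)/C=C(\C)C[C@H](O[Si](CC)(CC)CC)/C=C(\C)C[C@@H]1OC(C)(C)O[C@H]1C(C)=C | intermediate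
13 | (2E,5S,6E)-8-[(4S,5S)-2,2-dimethyl-5-(prop-1-en-2-yl)-1,3-dioxolan-4-yl]-3,7-dimethyl-5-[(triethylsilyl)oxy]octa-2,6-dienoic acid | OC(=O)/C=C(\C)C[C@H](O[Si](CC)(CC)CC)/C=C(\C)C[C@@H]1OC(C)(C)O[C@H]1C(C)=C | intermediate
14 | (2E,5S,6E)-8-[(4S,5S)-2,2-dimethyl-5-(prop-1-en-2-yl)-1,3-dioxolan-4-yl]-3,7-dimethyl-5-[(triethylsilyl)oxy]octa-2,6-dienoyl chloride | ClC(=O)/C=C(\C)C[C@H](O[Si](CC)(CC)CC)/C=C(\C)C[C@@H]1OC(C)(C)O[C@H]1C(C)=C | intermediate
15 | (5S,6E)-8-[(4S,5S)-2,2-dimethyl-5-(prop-1-en-2-yl)-1,3-dioxolan-4-yl]-7-methyl-3-methylidene-5-[(triethylsilyl)oxy]octa-1,6-dien-1-one (vinylketene) | O=C=CC(=C)C[C@H](O[Si](CC)(CC)CC)/C=C(\C)C[C@@H]1OC(C)(C)O[C@H]1C(C)=C | intermediate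
16 | (1R,4S,5R,7R)-7-{[(4S,5S)-2,2-dimethyl-5-(prop-1-en-2-yl)-1,3-dioxolan-4-yl]methyl}-7-methyl-2-methylidene-4-[(triethylsilyl)oxy]bicyclo[3.1.1]heptan-6-one | O=C1[C@@H]2C(=C)C[C@H](O[Si](CC)(CC)CC)[C@H]1[C@]2(C)C[C@@H]1OC(C)(C)O[C@H]1C(C)=C | intermediate
17 | N'-[(1R,4S,5S,7R)-7-{[(4S,5S)-2,2-dimethyl-5-(prop-1-en-2-yl)-1,3-dioxolan-4-yl]methyl}-7-methyl-2-methylidene-4-[(triethylsilyl)oxy]bicyclo[3.1.1]heptan-6-ylidene]-4-methylbenzenesulfonohydrazide | Cc1ccc(cc1)S(=O)(=O)NN=C1[C@@H]2C(=C)C[C@H](O[Si](CC)(CC)CC)[C@H]1[C@]2(C)C[C@@H]1OC(C)(C)O[C@H]1C(C)=C | intermediate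
18 | N'-[(1R,4S,5S,7R)-7-{[(4S,5S)-2,2-dimethyl-5-(prop-1-en-2-yl)-1,3-dioxolan-4-yl]methyl}-4-hydroxy-7-methyl-2-methylidenebicyclo[3.1.1]heptan-6-ylidene]-4-methylbenzenesulfonohydrazide | Cc1ccc(cc1)S(=O)(=O)NN=C1[C@@H]2C(=C)C[C@H](O)[C@H]1[C@]2(C)C[C@@H]1OC(C)(C)O[C@H]1C(C)=C | intermediate
19 | N'-[(1R,5S,7R)-7-{[(4S,5S)-2,2-dimethyl-5-(prop-1-en-2-yl)-1,3-dioxolan-4-yl]methyl}-7-methyl-2-methylidene-4-oxobicyclo[3.1.1]heptan-6-ylidene]-4-methylbenzenesulfonohydrazide | Cc1ccc(cc1)S(=O)(=O)NN=C1[C@@H]2C(=C)CC(=O)[C@H]1[C@]2(C)C[C@@H]1OC(C)(C)O[C@H]1C(C)=C | intermediate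
20 | N'-[(1R,5S,7R)-7-{[(4S,5S)-2,2-dimethyl-5-(prop-1-en-2-yl)-1,3-dioxolan-4-yl]methyl}-2,7-dimethyl-4-oxobicyclo[3.1.1]hept-2-en-6-ylidene]-4-methylbenzenesulfonohydrazide | Cc1ccc(cc1)S(=O)(=O)NN=C1[C@@H]2C(C)=CC(=O)[C@H]1[C@]2(C)C[C@@H]1OC(C)(C)O[C@H]1C(C)=C | intermediate
21 | N'-[(1S,2R,4S,5S,7R,8R)-4,5-(isopropylidenedioxy)-2,6,6,9-tetramethyl-11-oxotricyclo[5.4.0.0^2,8]undec-9-en-7-yl]-4-methylbenzenesulfonohydrazide (N on the face that becomes C7–H) | CC1(C)O[C@@H]2[C@@H](O1)C[C@@]3(C)[C@@H]4C(=O)C=C(C)[C@H]3[C@]4(NNS(=O)(=O)c1ccc(C)cc1)C2(C)C | intermediate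
22 | (1S,2R,4S,5S,7R,8R)-7-diazenyl-4,5-(isopropylidenedioxy)-2,6,6,9-tetramethyltricyclo[5.4.0.0^2,8]undec-9-en-11-one | CC1(C)O[C@@H]2[C@@H](O1)C[C@@]3(C)[C@@H]4C(=O)C=C(C)[C@H]3[C@]4(N=N)C2(C)C | intermediate
23 | (1R,2R,4S,5S,7S,8R)-4,5-(isopropylidenedioxy)-2,6,6,9-tetramethyltricyclo[5.4.0.0^2,8]undec-9-en-11-one | CC1(C)O[C@@H]2[C@@H](O1)C[C@@]3(C)[C@@H]4C(=O)C=C(C)[C@H]3[C@@H]4C2(C)C | intermediate
24 | (1R,2R,4S,5S,7S,8R)-4,5-dihydroxy-2,6,6,9-tetramethyltricyclo[5.4.0.0^2,8]undec-9-en-11-one | O[C@@H]1[C@@H](O)C[C@@]2(C)[C@@H]3C(=O)C=C(C)[C@H]2[C@@H]3C1(C)C | intermediate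
25 | (2S)-2-methylbutanoic anhydride | CC[C@H](C)C(=O)OC(=O)[C@@H](C)CC | starting material
26 | (1R,2R,4S,5S,7S,8R)-5-hydroxy-2,6,6,9-tetramethyl-11-oxotricyclo[5.4.0.0^2,8]undec-9-en-4-yl (2S)-2-methylbutanoate | O[C@@H]1[C@@H](OC(=O)[C@@H](C)CC)C[C@@]2(C)[C@@H]3C(=O)C=C(C)[C@H]2[C@@H]3C1(C)C | intermediate
27 | angelic acid, (2Z)-2-methylbut-2-enoic acid | C/C=C(/C)C(=O)O | starting material
28 | (2Z)-2-methylbut-2-enoic 2,4,6-trichlorobenzoic anhydride | C/C=C(/C)C(=O)OC(=O)c1c(Cl)cc(Cl)cc1Cl | intermediate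
29 | (1R,2R,4S,5S,7S,8R)-2,6,6,9-tetramethyl-4-{[(2S)-2-methylbutanoyl]oxy}-11-oxotricyclo[5.4.0.0^2,8]undec-9-en-5-yl (2Z)-2-methylbut-2-enoate | C/C=C(/C)C(=O)O[C@@H]1[C@@H](OC(=O)[C@@H](C)CC)C[C@@]2(C)[C@@H]3C(=O)C=C(C)[C@H]2[C@@H]3C1(C)C | target

## Step count and risks

Total step count: 16. Longest linear sequence: 16 steps (1 → 3 → 5 → … → 29).

**Step 13 (radical ring closure).** Likely failure: the tertiary radical is reduced to the isopropyl group before the slow 7-exo addition, or the iron hydride attacks the enone. The fallback sets out from 20 and comes back at 23. It separates radical generation from ring closure: Markovnikov hydrobromination of the isopropenyl group of 20 (Co(acac)2, t-BuOOH, Et3SiH, TsBr) gives the tertiary bromide F1. Slow syringe-pump addition of Bu3SnH/AIBN to F1 in benzene at 80 °C then runs a tin hydride chain at low stannane concentration, in which the tertiary radical adds to the C=N carbon and the hydrazinyl radical takes hydrogen from the stannane. This gives the same tosylhydrazide 21, which Et3N converts through 22 into 23.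

**Step 10 (ketene [2+2]).** Likely failure: loss of the silyloxy group from the dienolate stage, ketene oligomerisation, or a poor facial ratio. The fallback sets out from 13 and comes back at 16, using a keteniminium in place of the ketene. Acid chloride 14 is quenched with Me2NH to give the N,N-dimethylamide F2. Tf2O and 2,4,6-collidine in 1,2-dichloroethane turn F2 into the much more electrophilic vinylketeniminium triflate F3, which closes at or below room temperature to the cyclobutaniminium triflate F4. Aqueous NaHCO3 hydrolyses F4 to ketone 16.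

**Step 16 (angelate on the neopentyl-type C5 hydroxyl).** Likely failure: no acylation, or Z to E drift to the tiglate at 75 °C. The fallback sets out from 26 and comes back at 29, building the double bond on the ester instead of transferring it. Alcohol 26 is esterified with 2-[bis(2,2,2-trifluoroethoxy)phosphoryl]propanoic acid (DCC, DMAP) to give the phosphonate ester F5, a mixture at the phosphonate carbon. Still–Gennari olefination of F5 (KN(SiMe3)2, 18-crown-6, THF, −78 °C, acetaldehyde) gives the Z-configured 2-methylbut-2-enoate 29.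

## Further compounds

F1 | step 13 | tertiary bromide: 20 with the prop-1-en-2-yl group changed into 2-bromopropan-2-yl, all stereocentres as in 20 | Cc1ccc(cc1)S(=O)(=O)NN=C1[C@@H]2C(C)=CC(=O)[C@H]1[C@]2(C)C[C@@H]1OC(C)(C)O[C@H]1C(C)(C)Br
F2 | step 10 | N,N-dimethylamide of acid 13 | CN(C)C(=O)/C=C(\C)C[C@H](O[Si](CC)(CC)CC)/C=C(\C)C[C@@H]1OC(C)(C)O[C@H]1C(C)=C
F3 | step 10 | vinylketeniminium triflate, the N,N-dimethyliminium analogue of ketene 15 | C[N+](C)=C=CC(=C)C[C@H](O[Si](CC)(CC)CC)/C=C(\C)C[C@@H]1OC(C)(C)O[C@H]1C(C)=C.[O-]S(=O)(=O)C(F)(F)F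
F4 | step 10 | cyclobutaniminium triflate, the N,N-dimethyliminium salt of ketone 16 | C[N+](C)=C1[C@@H]2C(=C)C[C@H](O[Si](CC)(CC)CC)[C@H]1[C@]2(C)C[C@@H]1OC(C)(C)O[C@H]1C(C)=C.[O-]S(=O)(=O)C(F)(F)F
F5 | step 16 | C5 2-[bis(2,2,2-trifluoroethoxy)phosphoryl]propanoate of 26, epimers at the phosphonate carbon | CC(C(=O)O[C@@H]1[C@@H](OC(=O)[C@@H](C)CC)C[C@@]2(C)[C@@H]3C(=O)C=C(C)[C@H]2[C@@H]3C1(C)C)P(=O)(OCC(F)(F)F)OCC(F)(F)F
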